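**Plan**

1. The retrosynthesis first undoes the end groups: both phenols go back to methoxymethyl (MOM) ethers, the C1/C4 quinone goes back to a 1,2,4-trimethoxynaphthalene, and the C7–CH3 bond is cut back to C7–Br.
2. Ring B is then cut at C6–C7 and C7–C8. C7 lies between the benzyl-bearing C6 and the aryl-bearing C8, and C5 is an unsubstituted CH, so ring B is the five-membered ring of a 3-aryl-2-benzyl-1H-indene with one carbon inserted into its C2=C3 bond.
3. The indene is cut at C3–aryl (aryllithium plus indanone C=O) and at C2–CH2Ar (aldol with protected vanillin). The indanone is cut at its aryl–C(=O) bond (Friedel–Crafts) and the side chain at the cinnamic C=C (Knoevenagel–Doebner).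
4. Forward: ring A is bought as 2,4,5-trimethoxybenzaldehyde, the five-membered ring closes in step 3, benzyl and aryl groups are attached in steps 5–9, the five-membered ring is enlarged to ring B in step 10, and methyl, quinone and free phenols follow.
5. Stereochemistry: the target has no stereocentre and no stereogenic double bond. The stereocentres of the indanone, indanol and cyclopropane intermediates are formed racemic and are erased by dehydration and ring opening.

Key step: step 10

Remark: Ar stands for 3-methoxy-4-(methoxymethoxy)phenyl. Naphthalene positions carry the numbers of the target quinone. The benzo positions 4, 6, 7 of the indanones become 7, 5, 4 of the indene, because the ring is renumbered once the carbonyl carbon has become C3.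

Assumption: both phenols are carried as MOM ethers, which tolerate base, hydrogenation, organolithium reagents and the carbene step and are removed in acidic methanol without harm to the methoxyquinone.

**Route**

Step 1
Reactants: 1 2,4,5-trimethoxybenzaldehyde; 2 malonic acid
Product: 4 (E)-3-(2,4,5-trimethoxyphenyl)prop-2-enoic acid, via arylidenemalonic acid 3 (not isolated)
Conditions: pyridine, piperidine (cat.), 100 °C
Reagents that add atoms: none
Why: Knoevenagel–Doebner condensation, in which the amine-catalysed condensation product loses CO2 in hot pyridine and gives the E-cinnamic acid.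

Step 2
Reactants: 4 (E)-3-(2,4,5-trimethoxyphenyl)prop-2-enoic acid
Product: 5 3-(2,4,5-trimethoxyphenyl)propanoic acid
Conditions: H2 (1 atm), 10% Pd/C, EtOAc/MeOH, rt
Reagents that add atoms: none
Why: Catalytic hydrogenation of the conjugated C=C, which leaves the arene, the methyl ethers and the carboxylic acid untouched.

Step 3
Reactants: 5 3-(2,4,5-trimethoxyphenyl)propanoic acid
Product: 6 4,6,7-trimethoxyindan-1-one
Conditions: polyphosphoric acid, 80 °C
Reagents that add atoms: none
Why: Intramolecular Friedel–Crafts acylation, in which the acylium ion can reach only the free ortho carbon C6 (activated by the adjacent 5-methoxy group), as in the standard closure of 3-(2,5-dimethoxyphenyl)propanoic acid to 4,7-dimethoxyindan-1-one.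

Step 4
Reactants: 7 vanillin
Product: 8 3-methoxy-4-(methoxymethoxy)benzaldehyde
Conditions: MOMCl, K2CO3, acetone, 0 °C → rt
Reagents that add atoms: chloromethyl methyl ether (MOMCl), COCCl
Why: O-alkylation of the phenoxide by the reactive α-chloro ether (MOM protection), with an aldehyde that cannot enolize.

Step 5
Reactants: 6 4,6,7-trimethoxyindan-1-one; 8 3-methoxy-4-(methoxymethoxy)benzaldehyde
Product: 10 (E)-2-(ArCH=)-4,6,7-trimethoxyindan-1-one, via aldol adduct 9 (not isolated)
Conditions: KOH, MeOH, rt
Reagents that add atoms: none
Why: Claisen–Schmidt condensation, in which only the indanone can enolize and E1cB loss of water from the aldol gives the conjugated E-benzylidene ketone (aryl trans to the carbonyl carbon).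

Step 6
Reactants: 10 (E)-2-(ArCH=)-4,6,7-trimethoxyindan-1-one
Product: 11 racemic 2-(ArCH2)-4,6,7-trimethoxyindan-1-one
Conditions: H2 (1 atm), 10% Pd/C, EtOAc, rt, stopped after uptake of one equivalent
Reagents that add atoms: none
Why: Catalytic hydrogenation of the enone C=C, which is faster than reduction of the electron-rich aryl ketone and does not touch MOM ethers; the new C2 stereocentre is formed racemic and is erased in step 9.

Step 7
Reactants: 12 4-bromo-2-methoxyphenol
Product: 13 4-bromo-2-methoxy-1-(methoxymethoxy)benzene
Conditions: MOMCl, K2CO3, acetone, 0 °C → rt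
Reagents that add atoms: chloromethyl methyl ether (MOMCl), COCCl
Why: O-alkylation of the phenoxide by the α-chloro ether (MOM protection), which removes the acidic proton before lithiation.

Step 8
Reactants: 13 4-bromo-2-methoxy-1-(methoxymethoxy)benzene; 11 racemic 2-(ArCH2)-4,6,7-trimethoxyindan-1-one
Product: 15 racemic 1-Ar-2-(ArCH2)-4,6,7-trimethoxyindan-1-ol as a diastereomer mixture, via aryllithium 14 (not isolated)
Conditions: 13, n-BuLi, THF, −78 °C; then 11, −78 → 0 °C; H2O
Reagents that add atoms: none
Why: Bromine–lithium exchange followed by 1,2-addition of the aryllithium to the ketone, helped by chelation of lithium between the carbonyl oxygen and the 7-methoxy group; the relative configuration of the two stereocentres is irrelevant because both are removed in step 9.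

Step 9
Reactants: 15 racemic 1-Ar-2-(ArCH2)-4,6,7-trimethoxyindan-1-ol
Product: 16 3-Ar-2-(ArCH2)-4,5,7-trimethoxy-1H-indene
Conditions: PPTS (cat.), toluene, 4 Å molecular sieves, 60 °C
Reagents that add atoms: none
Why: Acid-catalysed E1 dehydration through a tertiary, doubly benzylic, alkoxy-stabilized cation whose only β-hydrogen is on C2, so that only the tetrasubstituted C2=C3 alkene can form, while the weak pyridinium acid spares the MOM ethers and does not reprotonate the product.

Step 10
Reactants: 16 3-Ar-2-(ArCH2)-4,5,7-trimethoxy-1H-indene; 17 bromoform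
Product: 19 8-Ar-6-(ArCH2)-7-bromo-1,2,4-trimethoxynaphthalene, via dibromocyclopropane 18 (not isolated)
Conditions: KOt-Bu (excess), CHBr3 added slowly, toluene, −20 °C → rt, then 50 °C
Reagents that add atoms: none
Why: t-Butoxide removes HBr from bromoform by α-elimination, and the electrophilic singlet dibromocarbene adds in one concerted cheletropic [2+1] step to the electron-rich tetrasubstituted C2=C3 bond of 16, which makes both new bonds (C6–C7 and C7–C8 in naphthalene numbering) and gives the cis-fused gem-dibromocyclopropane 18. The strained cyclopropane then opens by a thermally allowed two-electron disrotatory electrocyclic reaction in which the bromide syn to the five-membered ring leaves and the old C2–C3 bond breaks, so that a six-membered 2-bromoallyl cation stabilized by the aryl group and the trimethoxybenzo ring results, and base removes a proton from the former C1 methylene (C5) to aromatize ring B. The closest known reaction type is the dihalocarbene ring expansion of indenes to 2-halonaphthalenes. Ring B is therefore closed not by cyclization of a chain but by ring enlargement: a three-membered ring is closed onto the five-membered ring and electrocyclic cleavage of the shared bond leaves the six-membered ring. No stereocentre remains in 19; the two quaternary centres of 18 can only be cis because of the ring fusion and both become sp2 on opening. The step needs insertion between the aryl- and benzyl-bearing carbons only, which is secured because the conjugated 3-aryl tautomer of the indene is the stable one and its stilbene-type C2=C3 bond is the only alkene and the most nucleophilic π bond, whereas the benzene rings and the acetal C–H bonds react much more slowly with the carbene, and slow addition of a small excess of bromoform limits a second addition to the product.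

Step 11
Reactants: 19 8-Ar-6-(ArCH2)-7-bromo-1,2,4-trimethoxynaphthalene
Product: 21 8-Ar-6-(ArCH2)-1,2,4-trimethoxy-7-methylnaphthalene, via naphthyllithium 20 (not isolated)
Conditions: n-BuLi, THF, −78 °C; MeI, −78 °C → rt
Reagents that add atoms: iodomethane, CI
Why: Bromine–lithium exchange followed by SN2 methylation of the aryllithium, with no other group in 19 that reacts with n-BuLi at −78 °C.

Step 12
Reactants: 21 8-Ar-6-(ArCH2)-1,2,4-trimethoxy-7-methylnaphthalene
Product: 22 8-Ar-6-(ArCH2)-2-methoxy-7-methylnaphthalene-1,4-dione
Conditions: (NH4)2Ce(NO3)6, MeCN/H2O, 0 °C, short reaction time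
Reagents that add atoms: water, O
Why: Oxidative demethylation of a para-dimethoxyarene by tetravalent cerium (two one-electron oxidations, attack of water at C1 and C4, loss of two methanol), which should occur on the trimethoxynaphthalene ring because it is by far the most easily oxidized ring and should give the para-quinone because that product is a stabilized vinylogous ester.

Step 13
Reactants: 22 8-Ar-6-(ArCH2)-2-methoxy-7-methylnaphthalene-1,4-dione
Product: 23 larreantin
Conditions: HCl (conc., cat.), MeOH, 40 °C
Reagents that add atoms: none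
Why: Acid-catalysed acetal cleavage (transacetalization of both aryl MOM ethers to methanol), tolerated by the methoxyquinone because any exchange of its vinylogous ester methoxy group with the solvent is degenerate.

**Compound list**

1 | 2,4,5-trimethoxybenzaldehyde | COc1cc(OC)c(C=O)cc1OC | starting material
2 | malonic acid | OC(=O)CC(O)=O | starting material
3 | 2-(2,4,5-trimethoxybenzylidene)malonic acid | COc1cc(OC)c(C=C(C(=O)O)C(=O)O)cc1OC | intermediate (not isolated)
4 | (E)-3-(2,4,5-trimethoxyphenyl)prop-2-enoic acid | COc1cc(OC)c(/C=C/C(=O)O)cc1OC | intermediate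
5 | 3-(2,4,5-trimethoxyphenyl)propanoic acid | COc1cc(OC)c(CCC(=O)O)cc1OC | intermediate
6 | 4,6,7-trimethoxy-2,3-dihydro-1H-inden-1-one | COc1cc(OC)c2c(c1OC)C(=O)CC2 | intermediate
7 | vanillin (4-hydroxy-3-methoxybenzaldehyde) | COc1cc(C=O)ccc1O | starting material
8 | 3-methoxy-4-(methoxymethoxy)benzaldehyde | COCOc1ccc(C=O)cc1OC | intermediate
9 | 2-{hydroxy[3-methoxy-4-(methoxymethoxy)phenyl]methyl}-4,6,7-trimethoxy-2,3-dihydro-1H-inden-1-one, racemic diastereomer mixture | COc1cc(OC)c2c(c1OC)C(=O)C(C(O)c3ccc(OCOC)c(OC)c3)C2 | intermediate (not isolated)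
10 | (E)-2-[3-methoxy-4-(methoxymethoxy)benzylidene]-4,6,7-trimethoxy-2,3-dihydro-1H-inden-1-one | COc1cc(OC)c2c(c1OC)C(=O)/C(=C/c3ccc(OCOC)c(OC)c3)C2 | intermediate
11 | 2-[3-methoxy-4-(methoxymethoxy)benzyl]-4,6,7-trimethoxy-2,3-dihydro-1H-inden-1-one, racemic | COc1cc(OC)c2c(c1OC)C(=O)C(Cc3ccc(OCOC)c(OC)c3)C2 | intermediate
12 | 4-bromo-2-methoxyphenol | COc1cc(Br)ccc1O | starting material
13 | 4-bromo-2-methoxy-1-(methoxymethoxy)benzene | COCOc1ccc(Br)cc1OC | intermediate
14 | [3-methoxy-4-(methoxymethoxy)phenyl]lithium | [Li]c1ccc(OCOC)c(OC)c1 | intermediate (not isolated)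
15 | 1-[3-methoxy-4-(methoxymethoxy)phenyl]-2-[3-methoxy-4-(methoxymethoxy)benzyl]-4,6,7-trimethoxy-2,3-dihydro-1H-inden-1-ol, racemic, both relative configurations | COc1cc(OC)c2c(c1OC)C(O)(c3ccc(OCOC)c(OC)c3)C(Cc3ccc(OCOC)c(OC)c3)C2 | intermediate
16 | 3-[3-methoxy-4-(methoxymethoxy)phenyl]-2-[3-methoxy-4-(methoxymethoxy)benzyl]-4,5,7-trimethoxy-1H-indene | COc1cc(OC)c2c(c1OC)C(c3ccc(OCOC)c(OC)c3)=C(Cc3ccc(OCOC)c(OC)c3)C2 | intermediate (precursor of the key step)
17 | bromoform (tribromomethane) | BrC(Br)Br | starting material
18 | 1,1-dibromo-2,3,5-trimethoxy-1a-[3-methoxy-4-(methoxymethoxy)phenyl]-6a-[3-methoxy-4-(methoxymethoxy)benzyl]-1,1a,6,6a-tetrahydrocyclopropa[a]indene (the gem-dibromocyclopropane across C2=C3 of 16), racemic, cis-fused | COc1cc(OC)c2c(c1OC)C1(c3ccc(OCOC)c(OC)c3)C(Br)(Br)C1(Cc3ccc(OCOC)c(OC)c3)C2 | intermediate (not isolated)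
19 | 7-bromo-1,2,4-trimethoxy-8-[3-methoxy-4-(methoxymethoxy)phenyl]-6-[3-methoxy-4-(methoxymethoxy)benzyl]naphthalene | COc1cc(OC)c2cc(Cc3ccc(OCOC)c(OC)c3)c(Br)c(-c3ccc(OCOC)c(OC)c3)c2c1OC | intermediate (product of the key step)
20 | {1,2,4-trimethoxy-8-[3-methoxy-4-(methoxymethoxy)phenyl]-6-[3-methoxy-4-(methoxymethoxy)benzyl]naphthalen-7-yl}lithium | COc1cc(OC)c2cc(Cc3ccc(OCOC)c(OC)c3)c([Li])c(-c3ccc(OCOC)c(OC)c3)c2c1OC | intermediate (not isolated)
21 | 1,2,4-trimethoxy-8-[3-methoxy-4-(methoxymethoxy)phenyl]-6-[3-methoxy-4-(methoxymethoxy)benzyl]-7-methylnaphthalene | COc1cc(OC)c2cc(Cc3ccc(OCOC)c(OC)c3)c(C)c(-c3ccc(OCOC)c(OC)c3)c2c1OC | intermediate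
22 | 2-methoxy-8-[3-methoxy-4-(methoxymethoxy)phenyl]-6-[3-methoxy-4-(methoxymethoxy)benzyl]-7-methylnaphthalene-1,4-dione | COC1=CC(=O)c2cc(Cc3ccc(OCOC)c(OC)c3)c(C)c(-c3ccc(OCOC)c(OC)c3)c2C1=O | intermediate
23 | larreantin, 8-(4-hydroxy-3-methoxyphenyl)-6-(4-hydroxy-3-methoxybenzyl)-2-methoxy-7-methylnaphthalene-1,4-dione | COC1=CC(=O)c2cc(Cc3ccc(O)c(OC)c3)c(C)c(-c3ccc(O)c(OC)c3)c2C1=O | target

**Step count**

Total: 13 steps. Longest linear sequence: 11 steps (steps 1, 2, 3, 5, 6, 8, 9, 10, 11, 12, 13, from 2,4,5-trimethoxybenzaldehyde). Steps 4 and 7 are one-step side branches.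

**Steps most likely to fail**

Step 10 (ring expansion). Three processes may defeat it. The carbene may add too slowly to the crowded tetrasubstituted alkene. t-Butoxide may move the indene double bond toward C1 through the indenide, so that the carbon is inserted at the wrong bond. A second carbene may add to the electron-rich naphthalene product. The fallback carries out the same one-carbon insertion on an enol ether before the aryl group is present and then introduces methyl and aryl by cross-coupling. It sets out from ketone 11 and comes back at 21.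
- Silylation of 11 (TBSOTf, Et3N, CH2Cl2) gives the silyl enol ether F1.
- Dibromocarbene (CHBr3, KOt-Bu, pentane, −20 °C) followed by Bu4NF should give the 2-bromo-1-naphthol F2 by the known ring expansion of indanone silyl enol ethers.
- Suzuki–Miyaura methylation of the bromide (trimethylboroxine, Pd(dppf)Cl2, K2CO3, dioxane/H2O, 90 °C) gives the 2-methyl-1-naphthol F3.
- Tf2O and pyridine give the naphthyl triflate F4.
- Suzuki–Miyaura coupling of F4 with the arylboronic acid F5 (made from 13 with n-BuLi, B(OMe)3 and water) under Pd(OAc)2, SPhos and K3PO4 in toluene/H2O at 100 °C returns to the route at 21.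

Step 12 (oxidation). Water may attack the radical cation at C2 instead of C4, so that ortho-quinone formation competes with para-quinone formation. The dialkoxybenzene rings or the diarylmethane CH2 may be oxidized. MOM groups may be lost in the acidic medium, after which the freed phenols are oxidized. The fallback takes the regiochemistry out of the oxidation by converging on a hydroxyquinone. It sets out from 21 and comes back at the target 23.
- 21 is oxidized as in step 12.
- The crude quinone mixture is heated with aqueous HCl in THF. This hydrolyses the vinylogous ester of either regioisomer and both MOM ethers to the single 2-hydroxy-1,4-naphthoquinone F6, the tautomer common to both series.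
- F6 is methylated with HCl in methanol (acid-catalysed vinylogous esterification, which gives the 2-methoxy-1,4-quinone) and so rejoins the route at 23.

Step 8 (aryllithium addition). The basic aryllithium may deprotonate the hindered, α-branched ketone instead of adding, so that the ketone is returned after work-up. The fallback makes the enolization productive. It sets out from 11 and comes back at 16, so steps 8 and 9 are bypassed.
- KN(SiMe3)2 and PhNTf2 (THF, −78 °C) give the enol triflate F7.
- Aryllithium 14 is transmetalated with ZnCl2 to the arylzinc chloride F8.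
- Negishi coupling of F7 with F8 (Pd(PPh3)4, THF, 60 °C) gives indene 16 directly.

Further compounds
F1 | step 10 | tert-butyl({2-[3-methoxy-4-(methoxymethoxy)benzyl]-4,5,7-trimethoxy-1H-inden-3-yl}oxy)dimethylsilane | COc1cc(OC)c2c(c1OC)C(O[Si](C)(C)C(C)(C)C)=C(Cc3ccc(OCOC)c(OC)c3)C2
F2 | step 10 | 2-bromo-5,7,8-trimethoxy-3-[3-methoxy-4-(methoxymethoxy)benzyl]naphthalen-1-ol | COc1cc(OC)c2cc(Cc3ccc(OCOC)c(OC)c3)c(Br)c(O)c2c1OC
F3 | step 10 | 5,7,8-trimethoxy-3-[3-methoxy-4-(methoxymethoxy)benzyl]-2-methylnaphthalen-1-ol | COc1cc(OC)c2cc(Cc3ccc(OCOC)c(OC)c3)c(C)c(O)c2c1OC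
F4 | step 10 | 5,7,8-trimethoxy-3-[3-methoxy-4-(methoxymethoxy)benzyl]-2-methylnaphthalen-1-yl trifluoromethanesulfonate | COc1cc(OC)c2cc(Cc3ccc(OCOC)c(OC)c3)c(C)c(OS(=O)(=O)C(F)(F)F)c2c1OC
F5 | step 10 | [3-methoxy-4-(methoxymethoxy)phenyl]boronic acid | COCOc1ccc(B(O)O)cc1OC
F6 | step 12 | 2-hydroxy-8-(4-hydroxy-3-methoxyphenyl)-6-(4-hydroxy-3-methoxybenzyl)-7-methylnaphthalene-1,4-dione | OC1=CC(=O)c2cc(Cc3ccc(O)c(OC)c3)c(C)c(-c3ccc(O)c(OC)c3)c2C1=O
F7 | step 8 | 2-[3-methoxy-4-(methoxymethoxy)benzyl]-4,5,7-trimethoxy-1H-inden-3-yl trifluoromethanesulfonate | COc1cc(OC)c2c(c1OC)C(OS(=O)(=O)C(F)(F)F)=C(Cc3ccc(OCOC)c(OC)c3)C2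
F8 | step 8 | chloro[3-methoxy-4-(methoxymethoxy)phenyl]zinc | COCOc1ccc([Zn]Cl)cc1OC
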